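**Plan**

Labels: lignan numbering is used. Core ring A = O7–C7–C8–C8'–C9' and ring B = O–C7'–C8'–C8–C9. S1 and S2 are the syringyl rings on C7' and C7. The glycerol units are a (G1 to G2, 7R,8S), b (G2 to S1, 7R,8R) and c (G3 to S2, 7S,8R).
Cuts: first the S1 aryl–C7' bond together with C8'–C9' of ring A, in one event. Next the C7'=C8' enol ether of ring B goes back to a lactol and a pentenyl chain, then C7–C8 (aldol) and S2–CHO (carbonylation). In the side chains, the three C7–C8 bonds (aldol) and the three ArO–CH2 bonds (ether synthesis) are cut.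
Enabling feature: C7' is bound to the ring-B oxygen and to the ring-fusion carbon C8', and C9' of ring A is an O–CH2 carbon at the formaldehyde level. Ring B can therefore be carried as a 2,3-dihydrofuran (enol ether C7'=C8') and C9' as the CH2 of a MEM acetal on O7. Ionisation then closes ring A at C8' and leaves C7' activated for arylation.
Forward: the threo diol 9 is made once and feeds both halves. Silylation, phenol release and a second ether/aldol/reduction/inversion round give aryl iodide 17 (unit b, then a). Inversion, formylation, aldol, acetal, reduction, alkene cleavage and dehydration give dihydrofuran 29 (unit c, ring B). Step 20 joins the halves and closes ring A, and two deprotections finish.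
Stereochemistry: three Evans syn aldols (auxiliary control) set C7/C8 of units b and c (one shared aldol, step 4), of unit a and of the core. Two Mitsunobu inversions at C7 turn threo into erythro (a, c). C8' and C7' are relayed from C8 in the key step: the tether enforces cis fusion and convex-face capture places the aryl group exo.

Key step: step 20

Remark: both enantiomers of 4-benzyl-3-(chloroacetyl)oxazolidin-2-one are taken as commercial. The anomeric centres of 27, 28 and 31 are mixtures and are left undefined. TBS = tert-butyldimethylsilyl, Bz = benzoyl, MEM = 2-methoxyethoxymethyl.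

Step 1
Reactants: 1 vanillin
Product: 2 4-(tert-butyldimethylsilyloxy)-3-methoxybenzaldehyde
Conditions: TBSCl, imidazole, CH2Cl2, rt
Reagents that add atoms: tert-butyldimethylsilyl chloride CC(C)(C)[Si](C)(C)Cl
Why: Phenol silylation (silyl ether formation) masks the acidic OH for the boron aldol reactions and gives one aldehyde that serves as G1, G2 and G3; no stereocentre is involved.

Step 2
Reactants: 3 2,6-dimethoxyphenol
Product: 4 4-iodo-2,6-dimethoxyphenol
Conditions: N-iodosuccinimide, MeCN, 0 °C
Reagents that add atoms: N-iodosuccinimide O=C1CCC(=O)N1I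
Why: Electrophilic aromatic iodination goes para to the free OH, the strongest donor, whose two ortho positions are blocked by OMe.

Step 3
Reactants: 4 4-iodo-2,6-dimethoxyphenol; 5 (S)-4-benzyl-3-(chloroacetyl)oxazolidin-2-one
Product: 6 (S)-4-benzyl-3-[2-(4-iodo-2,6-dimethoxyphenoxy)acetyl]oxazolidin-2-one
Conditions: K2CO3, NaI (cat.), acetone, 50 °C
Reagents that add atoms: none
Why: Williamson ether synthesis: the phenoxide displaces the activated α-chloride (iodide catalysis) in an SN2 reaction that tolerates the two ortho methoxy groups and leaves the auxiliary centre untouched.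

Step 4
Reactants: 6 (S)-aryloxyacetyl imide; 2 TBS-vanillin
Product: 8 (S)-4-benzyl-3-[(2S,3R)-3-(4-TBSO-3-methoxyphenyl)-3-hydroxy-2-(4-iodo-2,6-dimethoxyphenoxy)propanoyl]oxazolidin-2-one (syn aldol adduct), via Z-dibutylboron enolate 7 (not isolated)
Conditions: Bu2BOTf, Et3N, CH2Cl2, −78 to 0 °C; 2, −78 to 0 °C; then pH 7 buffer, MeOH, H2O2
Reagents that add atoms: dibutylboron triflate CCCCB(CCCC)OS(=O)(=O)C(F)(F)F (its Bu2B group stands in 7 only)
Why: Evans syn aldol: the Z-boron enolate 7 reacts through a chair Zimmerman–Traxler transition state on the face away from the benzyl group of the (S)-auxiliary, which sets both new centres (2S,3R in the imide, 8R and 7R in lignan numbering, threo), a reaction known for aryloxyacetyl imides of this kind.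

Step 5
Reactants: 8 syn aldol adduct
Product: 9 (1R,2R)-1-(4-TBSO-3-methoxyphenyl)-2-(4-iodo-2,6-dimethoxyphenoxy)propane-1,3-diol (threo diol 7R,8R)
Conditions: NaBH4, THF/H2O, 0 °C to rt
Reagents that add atoms: none
Why: Reductive removal of the auxiliary (borohydride reduction of an N-acyloxazolidinone) turns the activated imide carbonyl into the C9 alcohol without touching C7, C8, the aryl iodide or the aryl silyl ether.

Step 6
Reactants: 9 threo diol
Product: 10 7,9-bis-O-TBS ether of 9 (7R,8R)
Conditions: TBSOTf, 2,6-lutidine, CH2Cl2, 0 °C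
Reagents that add atoms: tert-butyldimethylsilyl triflate CC(C)(C)[Si](C)(C)OS(=O)(=O)C(F)(F)F
Why: Silyl ether formation; silyl groups and not esters are chosen for unit b because the G2 phenol is freed next and a C7 ester para to a phenoxide would leave to give a quinone methide.

Step 7
Reactants: 10 tris-TBS ether
Product: 11 4-[(1R,2R)-1,3-bis(TBSO)-2-(4-iodo-2,6-dimethoxyphenoxy)propyl]-2-methoxyphenol
Conditions: KHF2, MeOH, rt
Reagents that add atoms: none
Why: Chemoselective desilylation: bifluoride cleaves the aryl silyl ether (phenoxide is the better leaving group) and spares the two alkyl silyl ethers at room temperature.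

Step 8
Reactants: 11 G2 phenol; 12 (R)-4-benzyl-3-(chloroacetyl)oxazolidin-2-one
Product: 13 (R)-4-benzyl-3-(aryloxyacetyl)oxazolidin-2-one in which the aryloxy group is the G2 oxygen of 11 (unit b 7R,8R)
Conditions: K2CO3, NaI (cat.), acetone, 45 °C
Reagents that add atoms: none
Why: Williamson ether synthesis (SN2 at the α-chloro imide) forms the G2 O–CH2 bond, and the C7 silyloxy group is too poor a leaving group for quinone methide formation under these mild basic conditions.

Step 9
Reactants: 13 (R)-imide; 2 TBS-vanillin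
Product: 15 syn aldol adduct of 13 (new centres 2R,3S; unit b 7R,8R unchanged), via Z-dibutylboron enolate 14 (not isolated)
Conditions: Bu2BOTf, Et3N, CH2Cl2, −78 to 0 °C; 2, −78 to 0 °C; then pH 7 buffer, MeOH, H2O2
Reagents that add atoms: dibutylboron triflate CCCCB(CCCC)OS(=O)(=O)C(F)(F)F (its Bu2B group stands in 14 only)
Why: Evans syn aldol under control of the (R)-auxiliary (chair transition state, face away from the benzyl group) sets C8 and C7 of unit a as the mirror image of step 4 (8S and 7S after reduction), independent of the remote centres of unit b.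

Step 10
Reactants: 15 syn aldol adduct
Product: 16 threo diol of unit a (7S,8S) on the bis-TBS unit b (7R,8R)
Conditions: NaBH4, THF/H2O, 0 °C to rt
Reagents that add atoms: none
Why: Borohydride reduction of the N-acyloxazolidinone frees the C9 alcohol of unit a and the auxiliary and leaves silyl ethers, aryl iodide and all stereocentres untouched.

Step 11
Reactants: 16 threo diol
Product: 17 fragment 1: S1 aryl iodide carrying unit b (7R,8R; 7,9-bis-OTBS) and unit a (7R,8S; 7,9-dibenzoate) and the G1 phenol as TBS ether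
Conditions: BzOH, PPh3, DIAD, toluene, 0 °C to rt
Reagents that add atoms: benzoic acid OC(=O)c1ccccc1
Why: Mitsunobu esterification of both hydroxyl groups: the primary C9 alcohol is simply acylated while the benzylic C7 alcohol is displaced by benzoate in an SN2 reaction with inversion (7S to 7R), so that the threo diol becomes the protected erythro unit a in one operation, as known for the C7 inversion of arylglycerol β-aryl ethers.

Step 12
Reactants: 9 threo diol
Product: 18 (1S,2R)-1-(4-TBSO-3-methoxyphenyl)-2-(4-iodo-2,6-dimethoxyphenoxy)propane-1,3-diyl dibenzoate (erythro 7S,8R)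
Conditions: BzOH, PPh3, DIAD, toluene, 0 °C to rt
Reagents that add atoms: benzoic acid OC(=O)c1ccccc1
Why: Mitsunobu esterification of both hydroxyl groups acylates C9–OH and inverts the benzylic C7 centre by SN2 displacement (7R to 7S), which turns the common threo diol into the protected erythro unit c.

Step 13
Reactants: 18 erythro dibenzoate iodide
Product: 19 4-[(1S,2R)-1,3-bis(benzoyloxy)-1-(4-TBSO-3-methoxyphenyl)propan-2-yloxy]-3,5-dimethoxybenzaldehyde
Conditions: Pd(PPh3)4 (cat.), CO (balloon), Bu3SnH (slow addition), THF, 50 °C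
Reagents that add atoms: carbon monoxide [C-]#[O+]
Why: Palladium-catalysed reductive carbonylation of an aryl iodide (oxidative addition to zerovalent palladium, CO insertion, hydride transfer from tin) runs under neutral conditions that spare the benzoates and the silyl ether.

Step 14
Reactants: 20 (R)-4-benzyloxazolidin-2-one; 21 pent-4-enoyl chloride
Product: 22 (R)-4-benzyl-3-(pent-4-enoyl)oxazolidin-2-one
Conditions: Et3N, DMAP (cat.), CH2Cl2, 0 °C to rt
Reagents that add atoms: none
Why: N-acylation of the oxazolidinone with an acid chloride under DMAP catalysis is a standard way to the acyl imide and does not touch the auxiliary centre.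

Step 15
Reactants: 22 (R)-pentenoyl imide; 19 aldehyde
Product: 24 (R)-4-benzyl-3-[(2R)-2-[(R)-hydroxy(aryl)methyl]pent-4-enoyl]oxazolidin-2-one with aryl = S2 ring carrying unit c (syn aldol adduct), via Z-dibutylboron enolate 23 (not isolated)
Conditions: Bu2BOTf, Et3N, CH2Cl2, −78 to 0 °C; 19, −78 to 0 °C; then pH 7 buffer, MeOH, H2O2
Reagents that add atoms: dibutylboron triflate CCCCB(CCCC)OS(=O)(=O)C(F)(F)F (its Bu2B group stands in 23 only)
Why: Evans syn aldol: enolate 23 adds through a chair transition state on the face away from the benzyl group of the (R)-auxiliary and sets C8 and C7 of the core (2R,3R in the imide, 8S and 7R in lignan numbering), the syn relation being the one that later places the S2 aryl group exo on ring A.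

Step 16
Reactants: 24 syn aldol adduct
Product: 25 O7-MEM ether of 24
Conditions: MEMCl, iPr2NEt, Bu4NI (cat.), CH2Cl2, 40 °C
Reagents that add atoms: 2-methoxyethoxymethyl chloride COCCOCCl
Why: Acetal formation (MEM ether) with the chloromethyl ether and a hindered amine base protects O7 and at the same time brings in C9' and the chelating arm that the key step needs.

Step 17
Reactants: 25 MEM ether
Product: 26 (7R,8S) primary alcohol: 2-[(R)-(aryl)(MEM-oxy)methyl]pent-4-en-1-ol, S configured at C2
Conditions: NaBH4, THF/H2O, 0 °C to rt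
Reagents that add atoms: none
Why: Borohydride reduction of the N-acyloxazolidinone is faster than attack on the benzoates and frees the C9 alcohol without touching C7 or C8.

Step 18
Reactants: 26 primary alcohol
Product: 27 lactol (ring B): 4-[(R)-(aryl)(MEM-oxy)methyl]oxolan-2-ol, S configured at C4 (C8)
Conditions: OsO4 (cat.), NaIO4, 2,6-lutidine, dioxane/H2O, rt
Reagents that add atoms: sodium periodate [Na+].[O-]I(=O)(=O)=O (source of the new oxygen); osmium tetroxide O=[Os](=O)(=O)=O (catalytic carrier)
Why: Lemieux–Johnson oxidation cleaves the terminal alkene to the C7' aldehyde, which closes with the C9 alcohol to the five-membered lactol, and avoids the risk that ozone poses to the electron-rich arenes.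

Step 19
Reactants: 27 lactol
Product: 29 fragment 2: (S)-3-[(R)-(aryl)(MEM-oxy)methyl]-2,3-dihydrofuran (7R,8S; enol ether C7'=C8'), via anomeric mesylate 28 (not isolated)
Conditions: MsCl, Et3N, CH2Cl2, −40 to 40 °C; chromatography on Et3N-treated silica
Reagents that add atoms: methanesulfonyl chloride CS(=O)(=O)Cl (its mesyl group stands in 28 only)
Why: Dehydration of a 2-deoxy lactol by way of its anomeric mesylate (elimination through the oxocarbenium ion with Et3N), the known route to furanoid glycals, gives the enol ether under basic conditions that keep the MEM acetal and C8 intact.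

Step 20
Reactants: 29 fragment 2 (dihydrofuran MEM ether); 17 fragment 1 (aryl iodide)
Product: 32 fully protected target (7R,8S,7'R,8'S core; four benzoates; four TBS ethers), via O7-chloromethyl ether 30 (not isolated), via bicyclic C7' chloride 31 (not isolated)
Conditions: NiCl2·DME (10 mol %), 2,6-bis(pyrazol-1-yl)pyridine (12 mol %), Zn dust, Me3SiCl, ZnCl2 (20 mol %), 2,6-di-tert-butyl-4-methylpyridine, 1,4-dioxane, rt, all components in one flask
Reagents that add atoms: chlorotrimethylsilane C[Si](C)(C)Cl (its chlorine stands in 30 and 31 only)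
Why: Proposed new method: ZnCl2 chelates the two outer oxygens of the MEM acetal and Me3SiCl removes the methoxyethoxide, so only the O7–C9' side is ionised (30 in equilibrium with the oxocarbenium ion O7=C9'H2), the nucleophilic β-carbon C8' of the ring-B enol ether attacks C9' in a Prins-type closure, chloride caps the new ring-B oxocarbenium ion at C7' as 31, monovalent nickel abstracts that chlorine to give the C7' α-oxy radical, the radical is captured by the aryl–nickel halide formed from 17 and zerovalent nickel, and reductive elimination from trivalent nickel makes the aryl–C7' bond while Zn regenerates the catalyst. The closest known reaction types are the nickel-catalysed reductive arylation of acetals by way of α-chloro ethers formed in situ with Me3SiCl and Zn, the reductive C-arylation of glycosyl halides with aryl iodides, the Lewis-acid cyclisation of mixed acetals of dihydrofuryl carbinols to furofuran acetals and nickel-catalysed radical cyclisation/aryl coupling tandems; what is new is their merger on a formaldehyde acetal. Ring A closes as a five-membered ring, endo with respect to the O7=C9' bond and exo with respect to the C7'=C8' bond, and if nickel abstracts chlorine from 30 before it ionises, the alkoxymethyl radical reaches the same C7' radical by 5-exo-trig closure, so the polar and the radical channel converge. C8' is controlled by the three-atom tether C8–C7–O7, which lets C9' reach only the face of ring B that carries C7 and thus enforces the cis ring fusion relayed from C8 (8'S); C7' is controlled by the shape of the cis-fused bicycle, whose convex face, trans to the C8'–C9' bond, is the only open one for nickel, which places the aryl group exo (7'R). The step needs ring closure before aryl capture (secured by the intramolecular, polarity-matched enol ether and the low nickel concentration), ionisation of the acetal alone (the benzylic benzoates and silyl ethers bear a cation-destabilising β-aryloxy group, and Zn and the hindered pyridine remove traces of HCl that would protonate the enol ether), bond formation at C8' and not at C7' (the enol ether is polarised towards C8', which disfavours a 2-oxonia-Cope shift) and cross- over homocoupling (the aryl iodide reacts with zerovalent nickel, the α-chloro ether with monovalent nickel).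

Step 21
Reactants: 32 fully protected target
Product: 33 tetraol: units a and c free at O7 and O9; unit b 7,9-bis-OTBS; G1 and G3 phenols as TBS ethers
Conditions: iBu2AlH (excess), CH2Cl2, −78 °C; aq. potassium sodium tartrate
Reagents that add atoms: none
Why: Reductive ester cleavage converts the four benzoates into free alcohols at low temperature without base, and it is run while the phenols are still silylated so that no p-hydroxybenzyl ester can collapse to a quinone methide and scramble C7.

Step 22
Reactants: 33 tetraol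
Product: 34 target CNP0316493.1
Conditions: Bu4NF, AcOH, THF, 0 °C to rt
Reagents that add atoms: none
Why: Fluoride desilylation buffered with AcOH removes the two alkyl and the two aryl silyl ethers, and with OH as the only C7 substituent no quinone methide forms and no stereocentre is touched.

**Compound list**

1 | vanillin | COc1cc(C=O)ccc1O | starting material
2 | 4-(tert-butyldimethylsilyloxy)-3-methoxybenzaldehyde | COc1cc(C=O)ccc1O[Si](C)(C)C(C)(C)C | intermediate
3 | 2,6-dimethoxyphenol | COc1cccc(OC)c1O | starting material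
4 | 4-iodo-2,6-dimethoxyphenol | COc1cc(I)cc(OC)c1O | intermediate
5 | (S)-4-benzyl-3-(chloroacetyl)oxazolidin-2-one | O=C(CCl)N1C(=O)OC[C@@H]1Cc1ccccc1 | starting material
6 | (S)-4-benzyl-3-[2-(4-iodo-2,6-dimethoxyphenoxy)acetyl]oxazolidin-2-one | COc1cc(I)cc(OC)c1OCC(=O)N1C(=O)OC[C@@H]1Cc1ccccc1 | intermediate
7 | Z-dibutylboron enolate of 6 (not isolated) | CCCCB(CCCC)O/C(=C\Oc1c(OC)cc(I)cc1OC)N1C(=O)OC[C@@H]1Cc1ccccc1 | intermediate
8 | syn aldol adduct (2S,3R) on the (S)-auxiliary | COc1cc([C@@H](O)[C@@H](C(=O)N2C(=O)OC[C@@H]2Cc2ccccc2)Oc2c(OC)cc(I)cc2OC)ccc1O[Si](C)(C)C(C)(C)C | intermediate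
9 | threo diol (1R,2R), common to both halves | COc1cc([C@@H](O)[C@@H](CO)Oc2c(OC)cc(I)cc2OC)ccc1O[Si](C)(C)C(C)(C)C | intermediate
10 | 7,9-bis-O-TBS ether of 9 (7R,8R) | COc1cc([C@@H](O[Si](C)(C)C(C)(C)C)[C@@H](CO[Si](C)(C)C(C)(C)C)Oc2c(OC)cc(I)cc2OC)ccc1O[Si](C)(C)C(C)(C)C | intermediate
11 | G2 phenol (7R,8R; 7,9-bis-OTBS) | COc1cc([C@@H](O[Si](C)(C)C(C)(C)C)[C@@H](CO[Si](C)(C)C(C)(C)C)Oc2c(OC)cc(I)cc2OC)ccc1O | intermediate
12 | (R)-4-benzyl-3-(chloroacetyl)oxazolidin-2-one | O=C(CCl)N1C(=O)OC[C@H]1Cc1ccccc1 | starting material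
13 | (R)-aryloxyacetyl imide made from 11 | COc1cc([C@@H](O[Si](C)(C)C(C)(C)C)[C@@H](CO[Si](C)(C)C(C)(C)C)Oc2c(OC)cc(I)cc2OC)ccc1OCC(=O)N1C(=O)OC[C@H]1Cc1ccccc1 | intermediate
14 | Z-dibutylboron enolate of 13 (not isolated) | CCCCB(CCCC)O/C(=C\Oc1ccc([C@@H](O[Si](C)(C)C(C)(C)C)[C@@H](CO[Si](C)(C)C(C)(C)C)Oc2c(OC)cc(I)cc2OC)cc1OC)N1C(=O)OC[C@H]1Cc1ccccc1 | intermediate
15 | syn aldol adduct (new centres 2R,3S) on the (R)-auxiliary | COc1cc([C@H](O)[C@H](C(=O)N2C(=O)OC[C@H]2Cc2ccccc2)Oc2ccc([C@@H](O[Si](C)(C)C(C)(C)C)[C@@H](CO[Si](C)(C)C(C)(C)C)Oc3c(OC)cc(I)cc3OC)cc2OC)ccc1O[Si](C)(C)C(C)(C)C | intermediate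
16 | threo diol of unit a (7S,8S) on unit b (7R,8R) | COc1cc([C@H](O)[C@H](CO)Oc2ccc([C@@H](O[Si](C)(C)C(C)(C)C)[C@@H](CO[Si](C)(C)C(C)(C)C)Oc3c(OC)cc(I)cc3OC)cc2OC)ccc1O[Si](C)(C)C(C)(C)C | intermediate
17 | fragment 1, aryl iodide (unit a 7R,8S dibenzoate; unit b 7R,8R bis-OTBS) | COc1cc([C@@H](OC(=O)c2ccccc2)[C@H](COC(=O)c2ccccc2)Oc2ccc([C@@H](O[Si](C)(C)C(C)(C)C)[C@@H](CO[Si](C)(C)C(C)(C)C)Oc3c(OC)cc(I)cc3OC)cc2OC)ccc1O[Si](C)(C)C(C)(C)C | intermediate
18 | erythro dibenzoate iodide (1S,2R) | COc1cc([C@H](OC(=O)c2ccccc2)[C@@H](COC(=O)c2ccccc2)Oc2c(OC)cc(I)cc2OC)ccc1O[Si](C)(C)C(C)(C)C | intermediate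
19 | S2 aldehyde carrying unit c (7S,8R dibenzoate) | COc1cc([C@H](OC(=O)c2ccccc2)[C@@H](COC(=O)c2ccccc2)Oc2c(OC)cc(C=O)cc2OC)ccc1O[Si](C)(C)C(C)(C)C | intermediate
20 | (R)-4-benzyloxazolidin-2-one | O=C1N[C@H](Cc2ccccc2)CO1 | starting material
21 | pent-4-enoyl chloride | C=CCCC(=O)Cl | starting material
22 | (R)-4-benzyl-3-(pent-4-enoyl)oxazolidin-2-one | C=CCCC(=O)N1C(=O)OC[C@H]1Cc1ccccc1 | intermediate
23 | Z-dibutylboron enolate of 22 (not isolated) | CCCCB(CCCC)O/C(=C\CC=C)N1C(=O)OC[C@H]1Cc1ccccc1 | intermediate
24 | core syn aldol adduct (2R,3R) | O[C@H]([C@H](C(=O)N1C(=O)OC[C@H]1Cc1ccccc1)CC=C)c1cc(OC)c(O[C@H](COC(=O)c2ccccc2)[C@@H](OC(=O)c2ccccc2)c2ccc(O[Si](C)(C)C(C)(C)C)c(OC)c2)c(OC)c1 | intermediate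
25 | O7-MEM ether of 24 | COCCOCO[C@H]([C@H](C(=O)N1C(=O)OC[C@H]1Cc1ccccc1)CC=C)c1cc(OC)c(O[C@H](COC(=O)c2ccccc2)[C@@H](OC(=O)c2ccccc2)c2ccc(O[Si](C)(C)C(C)(C)C)c(OC)c2)c(OC)c1 | intermediate
26 | primary alcohol (7R,8S) | COCCOCO[C@H]([C@H](CO)CC=C)c1cc(OC)c(O[C@H](COC(=O)c2ccccc2)[C@@H](OC(=O)c2ccccc2)c2ccc(O[Si](C)(C)C(C)(C)C)c(OC)c2)c(OC)c1 | intermediate
27 | ring-B lactol (7R,8S; anomeric mixture) | COCCOCO[C@H]([C@@H]1COC(O)C1)c1cc(OC)c(O[C@H](COC(=O)c2ccccc2)[C@@H](OC(=O)c2ccccc2)c2ccc(O[Si](C)(C)C(C)(C)C)c(OC)c2)c(OC)c1 | intermediate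
28 | anomeric mesylate of 27 (not isolated) | COCCOCO[C@H]([C@@H]1COC(OS(C)(=O)=O)C1)c1cc(OC)c(O[C@H](COC(=O)c2ccccc2)[C@@H](OC(=O)c2ccccc2)c2ccc(O[Si](C)(C)C(C)(C)C)c(OC)c2)c(OC)c1 | intermediate
29 | fragment 2, 2,3-dihydrofuran MEM ether (7R,8S) | COCCOCO[C@H]([C@@H]1COC=C1)c1cc(OC)c(O[C@H](COC(=O)c2ccccc2)[C@@H](OC(=O)c2ccccc2)c2ccc(O[Si](C)(C)C(C)(C)C)c(OC)c2)c(OC)c1 | intermediate
30 | O7-chloromethyl ether (not isolated) | ClCO[C@H]([C@@H]1COC=C1)c1cc(OC)c(O[C@H](COC(=O)c2ccccc2)[C@@H](OC(=O)c2ccccc2)c2ccc(O[Si](C)(C)C(C)(C)C)c(OC)c2)c(OC)c1 | intermediate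
31 | bicyclic C7' chloride (7R,8S,8'S; anomeric mixture; not isolated) | ClC1OC[C@@H]2[C@H]1CO[C@H]2c1cc(OC)c(O[C@H](COC(=O)c2ccccc2)[C@@H](OC(=O)c2ccccc2)c2ccc(O[Si](C)(C)C(C)(C)C)c(OC)c2)c(OC)c1 | intermediate
32 | fully protected target | COc1cc([C@@H](OC(=O)c6ccccc6)[C@H](COC(=O)c6ccccc6)Oc2ccc([C@@H](O[Si](C)(C)C(C)(C)C)[C@@H](CO[Si](C)(C)C(C)(C)C)Oc3c(OC)cc([C@@H]4OC[C@@H]5[C@H]4CO[C@H]5c4cc(OC)c(O[C@H](COC(=O)c6ccccc6)[C@@H](OC(=O)c6ccccc6)c5ccc(O[Si](C)(C)C(C)(C)C)c(OC)c5)c(OC)c4)cc3OC)cc2OC)ccc1O[Si](C)(C)C(C)(C)C | intermediate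
33 | tetraol with four TBS ethers | COc1cc([C@@H](O)[C@H](CO)Oc2ccc([C@@H](O[Si](C)(C)C(C)(C)C)[C@@H](CO[Si](C)(C)C(C)(C)C)Oc3c(OC)cc([C@@H]4OC[C@@H]5[C@H]4CO[C@H]5c4cc(OC)c(O[C@H](CO)[C@@H](O)c5ccc(O[Si](C)(C)C(C)(C)C)c(OC)c5)c(OC)c4)cc3OC)cc2OC)ccc1O[Si](C)(C)C(C)(C)C | intermediate
34 | CNP0316493.1 | COc1cc([C@@H](O)[C@H](CO)Oc2ccc([C@@H](O)[C@@H](CO)Oc3c(OC)cc([C@@H]4OC[C@@H]5[C@H]4CO[C@H]5c4cc(OC)c(O[C@H](CO)[C@@H](O)c5ccc(O)c(OC)c5)c(OC)c4)cc3OC)cc2OC)ccc1O | target

**Step count**

Total step count: 22.
Longest linear sequence: 14 steps (3, 4, 6, 8, 9, 18, 19, 24, 25, 26, 27, 29, 32, 33, 34).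

**Steps most likely to fail**

1. Step 20 (bears the label "Proposed new method:").
 - What may go wrong:
  - aryl capture of the C9' centre before ring closure;
  - protonation of the enol ether by adventitious HCl;
  - transfer of the acetal carbon instead of ionisation on the O7 side;
  - reductive dimerisation or hydrodechlorination of the α-chloro ether at the zinc surface;
  - homocoupling of the aryl iodide.
 - The fallback separates the two events and replaces the radical cross-electrophile coupling by a polar arylation with a preformed organozinc. It uses only known reaction types, sets out from 29 and 17 and comes back at 32.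
 - Compound 29 is isomerised with catalytic Me3SiOTf (2,6-di-tert-butylpyridine, CH2Cl2, −78 °C). This is the known acetal-initiated Prins cyclisation of dihydrofuryl carbinol acetals, and it gives the isolable bicyclic 2-methoxyethyl acetal F1.
 - Compound 17 is converted by insertion of Zn dust in the presence of LiCl (THF, 50 °C), which tolerates esters, into the arylzinc iodide F2.
 - F1 is exchanged with Me3SiCl and catalytic ZnCl2 to the chloride 31. This is treated with F2 in toluene/THF from −20 °C to rt.
 - The coupling is the known SN1-type C-arylation of α-halo ethers and glycosyl halides by arylzinc reagents. Attack on the convex face of the oxocarbenium ion should give 32.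

2. Step 12 (step 11 is the same reaction type and shares the risk).
 - What may go wrong:
  - erosion of the inversion at C7 through ionisation of the electron-rich benzylic oxyphosphonium ion;
  - retention through participation of the C9 benzoate that forms first;
  - elimination.
 - The fallback replaces substitution by an oxidation/reduction sequence. It sets out from 9 and comes back at 18.
 - Selective acylation of the primary alcohol (BzCl, 2,4,6-collidine, CH2Cl2, −78 to −20 °C) gives the threo 9-monobenzoate F3.
 - Dess–Martin periodinane (NaHCO3, CH2Cl2) gives the 7-ketone F4.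
 - Chelation-controlled reduction with Zn(BH4)2 (Et2O, −40 °C) follows. A Cram chelate forms between the ketone and the C8 aryloxy oxygen, and hydride arrives from the side of the C8 hydrogen. This should favour the erythro 7-alcohol F5.
 - BzCl, pyridine and DMAP then give 18.

3. Step 19.
 - What may go wrong:
  - substitution of the anomeric mesylate by chloride without elimination;
  - acid-induced hydration or oligomerisation of the enol ether during formation or isolation;
  - loss of the MEM acetal.
 - The fallback replaces the amine-induced elimination by a neutral thermal syn elimination, as known for furanoid glycals. It sets out from 27 and comes back at 29.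
 - N-(phenylselanyl)phthalimide and Bu3P (CH2Cl2, −20 °C) convert the lactol into the anomeric phenyl selenide F6.
 - Oxidation with H2O2 in the presence of pyridine (THF, 0 °C) gives the selenoxide F7. It is not isolated and eliminates towards C8' on warming to rt to give 29.

**Further compounds**

F1 | step 20 | bicyclic 2-methoxyethyl acetal (7R,8S,8'S; anomeric mixture) | COCCOC1OC[C@@H]2[C@H]1CO[C@H]2c1cc(OC)c(O[C@H](COC(=O)c2ccccc2)[C@@H](OC(=O)c2ccccc2)c2ccc(O[Si](C)(C)C(C)(C)C)c(OC)c2)c(OC)c1
F2 | step 20 | arylzinc iodide derived from 17 | COc1cc([C@@H](OC(=O)c2ccccc2)[C@H](COC(=O)c2ccccc2)Oc2ccc([C@@H](O[Si](C)(C)C(C)(C)C)[C@@H](CO[Si](C)(C)C(C)(C)C)Oc3c(OC)cc([Zn]I)cc3OC)cc2OC)ccc1O[Si](C)(C)C(C)(C)C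
F3 | step 12 | threo 9-monobenzoate (7R,8R) | COc1cc([C@@H](O)[C@@H](COC(=O)c2ccccc2)Oc2c(OC)cc(I)cc2OC)ccc1O[Si](C)(C)C(C)(C)C
F4 | step 12 | 7-ketone (8R) | COc1cc(C(=O)[C@@H](COC(=O)c2ccccc2)Oc2c(OC)cc(I)cc2OC)ccc1O[Si](C)(C)C(C)(C)C
F5 | step 12 | erythro 7-alcohol 9-benzoate (7S,8R) | COc1cc([C@H](O)[C@@H](COC(=O)c2ccccc2)Oc2c(OC)cc(I)cc2OC)ccc1O[Si](C)(C)C(C)(C)C
F6 | step 19 | anomeric phenyl selenide (7R,8S; anomeric mixture) | COCCOCO[C@H]([C@@H]1COC([Se]c2ccccc2)C1)c1cc(OC)c(O[C@H](COC(=O)c2ccccc2)[C@@H](OC(=O)c2ccccc2)c2ccc(O[Si](C)(C)C(C)(C)C)c(OC)c2)c(OC)c1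
F7 | step 19 | selenoxide of F6 (not isolated) | COCCOCO[C@H]([C@@H]1COC([Se](=O)c2ccccc2)C1)c1cc(OC)c(O[C@H](COC(=O)c2ccccc2)[C@@H](OC(=O)c2ccccc2)c2ccc(O[Si](C)(C)C(C)(C)C)c(OC)c2)c(OC)c1
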